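**Plan**

- Target numbering: C1 = C–OH, C2 = C–tricosyl, C4 and C6 = C–OMe. The meta pair of oxygenated carbons C4/C6, each flanked by CH, with the alkyl chain on C2, is the alkylresorcinol (masked cyclohexane-1,3-dione) pattern. C1 is the ring carbon that a malonate delivers with a spare carboxyl attached.
- Retrosynthesis: C1–OH is traced back to C1–CHO and C1–CO2Me (aryl-to-oxygen migration), and the two O–CH3 bonds are cut. Ring bonds C1–C2 (Michael) and C5–C6 (Dieckmann) are then cut to (E)-heptacos-3-en-2-one and dimethyl malonate. Last, the enone C=C (ring bond C2–C3) is cut to tetracosanal and an acetonyl ylide.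
- Forward: the C23 chain is in place before the ring exists (alcohol → aldehyde → Wittig enone). The single carbocycle closes in one pot, is aromatised and O-methylated, and the ester carbon is exchanged for OH by way of the benzaldehyde.
- Stereochemistry: the target is achiral. Only the E-alkene matters (stabilised ylide), and the two racemic sp3 centres of the annulation product disappear on aromatisation.

Key step: step 3

Assumption: the target has no stereocentre or stereogenic axis, so it is one achiral compound and no enantiocontrol is needed; the racemic sp3 centres in 6–8 are drawn with relative configuration only.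

**Route**

Step 1
Reactants: 1 tetracosan-1-ol
Product: 2 tetracosanal
Conditions: IBX (1.5 equiv), EtOAc, 80 °C; filter
Reagents that add atoms: none
Why: Hypervalent-iodine (IBX) oxidation of a primary alcohol in hot ethyl acetate should dissolve the waxy C24 alcohol, stop at the aldehyde under anhydrous conditions and need only filtration as work-up.

Step 2
Reactants: 2 tetracosanal; 3 1-(triphenylphosphoranylidene)propan-2-one
Product: 4 (E)-heptacos-3-en-2-one
Conditions: 3 (1.2 equiv), toluene, 90 °C
Reagents that add atoms: none
Why: Wittig olefination with a carbonyl-stabilised ylide should give the conjugated enone with the E geometry typical of stabilised ylides, and an unhindered aliphatic aldehyde is an ideal partner.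

Step 3
Reactants: 4 (E)-heptacos-3-en-2-one; 5 dimethyl malonate
Product: 7 methyl rac-trans-2,4-dioxo-6-tricosylcyclohexane-1-carboxylate, via Michael adduct 6 (not isolated)
Conditions: 5 (1.2 equiv), NaOMe (1.3 equiv), MeOH–THF, reflux; then 1 M HCl, 0 °C
Reagents that add atoms: none
Why: Methoxide turns 5 into its soft stabilised anion, which adds 1,4 to enone 4 and joins the malonate carbon to the chain-bearing β-carbon (C1–C2 of the target); proton transfer then gives the terminal methyl-ketone enolate, whose carbon attacks one malonate ester carbonyl with loss of methoxide (C5–C6 of the target) in an intramolecular Claisen (Dieckmann) condensation. The closest known reaction type is the Michael–Dieckmann annulation of alk-3-en-2-ones with malonic esters, the classical laboratory entry to 5-alkylcyclohexane-1,3-diones and alkylresorcinols. The one ring formed, the six-membered carbocycle, closes by a 6-exo-trig (enolexo) acyl substitution. The two new sp3 centres (C1 and C6 of 7) arise racemic, with the trans arrangement expected because C1 stays epimerisable in base, and neither needs control since both become sp2 in step 4. The step needs 1,4- over 1,2-addition and closure through the CH3 enolate and not the internal CH2 enolate: the first is secured by the reversibility of malonate addition to the carbonyl, the second by ring size, since only the methyl-derived enolate reaches an ester through a six-membered transition state (the alternative would be a four-membered ring). All equilibria should be drained by deprotonation of the product to its vinylogous β-diketone enolate, which is protonated only on acidic work-up (7 is expected mainly as its enol tautomer).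

Step 4
Reactants: 7 methyl rac-trans-2,4-dioxo-6-tricosylcyclohexane-1-carboxylate
Product: 9 methyl 2,4-dihydroxy-6-tricosylbenzoate, via 3-bromo dione ester 8 (not isolated)
Conditions: Br2 (1.05 equiv), DMF, 20 °C, then 60 °C
Reagents that add atoms: none
Why: Bromination–dehydrobromination aromatisation of a cyclohexane-1,3-dione: the enol is brominated at C3 between the carbonyls, and the dienol form of 8 should lose HBr in a 1,4-sense to the resorcylate, the temperature being kept well below that at which bromide in DMF would dealkylate and decarboxylate the ester.

Step 5
Reactants: 9 methyl 2,4-dihydroxy-6-tricosylbenzoate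
Product: 10 methyl 2,4-dimethoxy-6-tricosylbenzoate
Conditions: MeI (4 equiv), K2CO3 (4 equiv), DMF, 50 °C
Reagents that add atoms: iodomethane, CI
Why: Williamson ether synthesis on both phenoxides; excess MeI in warm DMF should also methylate the hydrogen-bonded 2-OH, as is routine for orsellinate-type esters, while the ester is untouched.

Step 6
Reactants: 10 methyl 2,4-dimethoxy-6-tricosylbenzoate
Product: 11 (2,4-dimethoxy-6-tricosylphenyl)methanol
Conditions: LiAlH4 (2 equiv), THF, 0 °C to reflux; H2O/NaOH work-up
Reagents that add atoms: none
Why: Hydride reduction of an ester to the primary alcohol; LiAlH4 in refluxing THF is small and reactive enough for a di-ortho-substituted benzoate and leaves aryl methyl ethers intact.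

Step 7
Reactants: 11 (2,4-dimethoxy-6-tricosylphenyl)methanol
Product: 12 2,4-dimethoxy-6-tricosylbenzaldehyde
Conditions: IBX (1.5 equiv), EtOAc, 80 °C; filter
Reagents that add atoms: none
Why: IBX oxidation of a benzylic alcohol should stop cleanly at the aldehyde and spares the electron-rich ring, which has no free phenol at this stage.

Step 8
Reactants: 12 2,4-dimethoxy-6-tricosylbenzaldehyde
Product: 14 2,4-dimethoxy-6-tricosylphenol (target), via aryl formate 13 (not isolated)
Conditions: mCPBA (1.3 equiv), CH2Cl2, 0 °C to rt; aq NaHCO3 wash; then K2CO3 (cat.), MeOH–THF, rt, under argon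
Reagents that add atoms: 3-chloroperoxybenzoic acid, O=C(OO)c1cccc(Cl)c1
Why: Dakin-type Baeyer–Villiger oxidation: in the peracid adduct of the aldehyde the electron-rich, ortho/para-dimethoxylated aryl group should migrate to oxygen in preference to hydride, and mild methanolysis of formate 13 under inert gas releases the oxidation-prone phenol.

**Compound list**

1 | tetracosan-1-ol | CCCCCCCCCCCCCCCCCCCCCCCCO | starting material
2 | tetracosanal | CCCCCCCCCCCCCCCCCCCCCCCC=O | intermediate
3 | 1-(triphenylphosphoranylidene)propan-2-one | CC(=O)C=P(c1ccccc1)(c1ccccc1)c1ccccc1 | starting material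
4 | (E)-heptacos-3-en-2-one | CCCCCCCCCCCCCCCCCCCCCCC/C=C/C(C)=O | intermediate
5 | dimethyl malonate | COC(=O)CC(=O)OC | starting material
6 | dimethyl rac-2-(2-oxoheptacosan-4-yl)propanedioate (Michael adduct, racemic, not isolated) | CCCCCCCCCCCCCCCCCCCCCCCC(CC(C)=O)C(C(=O)OC)C(=O)OC | intermediate
7 | methyl rac-trans-2,4-dioxo-6-tricosylcyclohexane-1-carboxylate (racemate, ester and chain on opposite faces; one enantiomer drawn) | CCCCCCCCCCCCCCCCCCCCCCC[C@@H]1CC(=O)CC(=O)[C@H]1C(=O)OC | intermediate
8 | methyl rac-3-bromo-2,4-dioxo-6-tricosylcyclohexane-1-carboxylate (C3 epimers, not isolated) | CCCCCCCCCCCCCCCCCCCCCCC[C@@H]1CC(=O)C(Br)C(=O)[C@H]1C(=O)OC | intermediate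
9 | methyl 2,4-dihydroxy-6-tricosylbenzoate | CCCCCCCCCCCCCCCCCCCCCCCc1cc(O)cc(O)c1C(=O)OC | intermediate
10 | methyl 2,4-dimethoxy-6-tricosylbenzoate | CCCCCCCCCCCCCCCCCCCCCCCc1cc(OC)cc(OC)c1C(=O)OC | intermediate
11 | (2,4-dimethoxy-6-tricosylphenyl)methanol | CCCCCCCCCCCCCCCCCCCCCCCc1cc(OC)cc(OC)c1CO | intermediate
12 | 2,4-dimethoxy-6-tricosylbenzaldehyde | CCCCCCCCCCCCCCCCCCCCCCCc1cc(OC)cc(OC)c1C=O | intermediate
13 | 2,4-dimethoxy-6-tricosylphenyl formate (not isolated) | CCCCCCCCCCCCCCCCCCCCCCCc1cc(OC)cc(OC)c1OC=O | intermediate
14 | 2,4-dimethoxy-6-tricosylphenol (achiral) | CCCCCCCCCCCCCCCCCCCCCCCc1cc(OC)cc(OC)c1O | target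

**Step count**

Total steps: 8. Longest linear sequence: 8 steps (from tetracosan-1-ol 1).

**Steps most likely to fail**

Step 4. The resorcylate being formed is more nucleophilic than the dione, so bromination may run on into the aromatic ring, and prolonged heating with bromide in DMF may start to remove the ester; either would give mixtures. The fallback makes over-bromination the intended outcome. It sets out from 7: Br2 (3 equiv) in AcOH–CH2Cl2 at rt should aromatise and brominate both free ring positions to give methyl 3,5-dibromo-2,4-dihydroxy-6-tricosylbenzoate F1. Hydrogenolysis of both aryl bromides (H2, Pd/C, NaOAc, EtOAc–MeOH, rt) then returns to the route at 9.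

Step 8. The peracid may over-oxidise the electron-rich ring, the liberated phenol may be air-oxidised to a quinone during basic formate cleavage, or some formyl hydrogen may migrate instead of the aryl group. The fallback exchanges the carboxyl carbon for oxygen by a Hock-type route that uses neither peracid nor base. It sets out from ester 10: excess MeLi in THF (0 °C to rt) should give the tertiary carbinol 2-(2,4-dimethoxy-6-tricosylphenyl)propan-2-ol F2. Treatment with H2O2 and BF3·OEt2 in CH2Cl2 at 0 °C forms the benzylic hydroperoxide, the aryl group migrates to oxygen and the hemiketal collapses with loss of acetone, which returns to the route at 14 and bypasses 11–13.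

Step 3. The waxy enone may dissolve poorly in methanolic methoxide, so the Michael addition could be slow and reversible while enone self-condensation competes before the ring closes. The fallback reverses the polarity of the Michael partners but closes the same ring by the same Dieckmann bond. It sets out from aldehyde 2: Knoevenagel condensation with 5 (piperidine/AcOH cat., toluene, Dean–Stark) should give dimethyl 2-tetracosylidenepropanedioate F3. Enamine-catalysed conjugate addition of acetone (pyrrolidine cat., acetone–THF, rt) then gives the Michael adduct 6, here isolated. Cyclisation of 6 with NaOMe in MeOH–THF at reflux and acidic work-up returns to the route at 7.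

**Further compounds**

F1 | step 4 | methyl 3,5-dibromo-2,4-dihydroxy-6-tricosylbenzoate | CCCCCCCCCCCCCCCCCCCCCCCc1c(Br)c(O)c(Br)c(O)c1C(=O)OC
F2 | step 8 | 2-(2,4-dimethoxy-6-tricosylphenyl)propan-2-ol | CCCCCCCCCCCCCCCCCCCCCCCc1cc(OC)cc(OC)c1C(C)(C)O
F3 | step 3 | dimethyl 2-tetracosylidenepropanedioate | CCCCCCCCCCCCCCCCCCCCCCCC=C(C(=O)OC)C(=O)OC
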